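**Strategy**

Ring C is disconnected at C3–C4 and O1–C8a. The plan exploits the fact that O1 is attached to C8a of ring A, the carbon ortho to the C4 carbonyl, so this aryl ether bond can be formed by displacing a fluoride that the newly installed carbonyl activates. In one operation the magnesium enolate of a ring B α-alkoxy ketone is C-acylated by a ring A 2-fluorobenzoyl chloride, and the diketone enolate oxygen then closes ring C by intramolecular nucleophilic aromatic substitution. The acid chloride carries the 3-methoxy, 4-prenyloxy and 6-allyloxy groups beside the single 2-fluorine; the ketone is the 4-O-allyl, α-O-SEM derivative of acetovanillone. Fluoride-mediated and palladium-catalysed deprotections, both acid-free, finish the synthesis.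

Key step: step 9

**Remarks on the design**

- Abbreviations: prenyl = 3-methylbut-2-en-1-yl; allyl = prop-2-en-1-yl; SEM = [2-(trimethylsilyl)ethoxy]methyl. Flavone numbering (O1, C2–C8a, primed ring B) is used from 14 on.
- No protic acid is used once the prenyl ether is in place, because acid can cleave an aryl prenyl ether and add to its trisubstituted alkene. Both phenols are therefore allyl ethers and the C3 oxygen is a SEM ether.
- Allyl is avoided on the C3 oxygen because a 2-allyloxy-1,3-diketone enolate can undergo a [2,3]-shift. An acetal is avoided ortho to the acid chloride because it can close onto the acyl carbon.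
- The acid passes through the fluoride displacement as its prenyl ester, so that ester exchange with prenyl alkoxide is degenerate and no competing alkoxide is released.
- The acid chloride is made with a neutral α-chloroenamine, so that no HCl reaches the prenyl ether.

**Route**

Step 1
Reactants: 1 2,4-difluoro-3-methoxybenzoic acid
Product: 2 2,4-difluoro-6-hydroxy-3-methoxybenzoic acid
Conditions: Pd(OAc)2 (10 mol%), KOAc, benzoquinone (additive), O2 (1 atm), DMA, 115 °C
Reagents that add atoms: dioxygen, O=O
Why: Carboxylate-directed cyclopalladation by divalent palladium can take place only at C6–H, the one free position ortho to the carboxyl group, and the aryl–palladium bond is then oxygenated with O2 as terminal oxidant (carboxyl-directed C–H hydroxylation).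

Step 2
Reactants: 2 2,4-difluoro-6-hydroxy-3-methoxybenzoic acid
Product: 4 prenyl 6-(allyloxy)-2,4-difluoro-3-methoxybenzoate, via prenyl 2,4-difluoro-6-hydroxy-3-methoxybenzoate 3 (not isolated)
Conditions: prenyl bromide (1.0 equiv), KHCO3, DMF, rt; then allyl bromide, K2CO3, 50 °C
Reagents that add atoms: prenyl bromide, CC(C)=CCBr; allyl bromide, C=CCBr
Why: Hydrogencarbonate ionises only the carboxylic acid (the phenol stays hydrogen-bonded to the carbonyl group), so SN2 alkylation first gives the ester, and Williamson etherification of the phenol follows once carbonate is added.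

Step 3
Reactants: 4 prenyl 6-(allyloxy)-2,4-difluoro-3-methoxybenzoate; 5 3-methylbut-2-en-1-ol (prenyl alcohol)
Product: 6 prenyl 6-(allyloxy)-2-fluoro-3-methoxy-4-(prenyloxy)benzoate
Conditions: KN(SiMe3)2, 18-crown-6, THF, −20 °C → rt (alkoxide pre-formed)
Reagents that add atoms: none
Why: Nucleophilic aromatic substitution by addition–elimination should favour the C4 fluoride, which is para to the ester and flanked only by OMe and H, over the C2 fluoride wedged between OMe and the ester, since sequestering K+ suppresses ester-chelated delivery to C2.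

Step 4
Reactants: 6 prenyl 6-(allyloxy)-2-fluoro-3-methoxy-4-(prenyloxy)benzoate
Product: 7 6-(allyloxy)-2-fluoro-3-methoxy-4-(prenyloxy)benzoic acid
Conditions: LiOH, THF/H2O, 60 °C; then 1 M HCl to pH 3, 0 °C
Reagents that add atoms: lithium hydroxide, [Li+].[OH-]
Why: Ester saponification by acyl substitution should proceed cleanly because the now electron-rich ring resists fluoride displacement by hydroxide, and the brief cold acidification spares the prenyl ether.

Step 5
Reactants: 7 6-(allyloxy)-2-fluoro-3-methoxy-4-(prenyloxy)benzoic acid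
Product: 8 6-(allyloxy)-2-fluoro-3-methoxy-4-(prenyloxy)benzoyl chloride
Conditions: 1-chloro-N,N,2-trimethylprop-1-en-1-amine, CH2Cl2, 0 °C → rt; concentrate, use crude
Reagents that add atoms: 1-chloro-N,N,2-trimethylprop-1-en-1-amine, CC(C)=C(Cl)N(C)C
Why: The α-chloroenamine converts the acid into the acid chloride through an acyloxyiminium chloride under neutral conditions, releasing only an amide and no HCl.

Step 6
Reactants: 9 1-(4-hydroxy-3-methoxyphenyl)ethanone (acetovanillone)
Product: 10 1-[4-(allyloxy)-3-methoxyphenyl]ethanone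
Conditions: allyl bromide, K2CO3, acetone, reflux
Reagents that add atoms: allyl bromide, C=CCBr
Why: Williamson etherification of the phenoxide, needed because the free phenol would not survive the oxidant of the next step.

Step 7
Reactants: 10 1-[4-(allyloxy)-3-methoxyphenyl]ethanone
Product: 12 1-[4-(allyloxy)-3-methoxyphenyl]-2-hydroxyethanone, via hydroxy dimethyl acetal 11 (not isolated)
Conditions: PhI(OAc)2, KOH, MeOH, 0 °C → rt; then 1 M HCl, THF, rt
Reagents that add atoms: water, O (carbonyl oxygen of 12); methanol, CO (methoxy groups of 11 only)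
Why: Hypervalent-iodine α-hydroxylation of an aryl methyl ketone, in which the enolate is captured by trivalent iodine, methoxide adds to the carbonyl and expels iodobenzene to give a methoxy epoxide that methanol opens to the α-hydroxy dimethyl acetal, followed by acetal hydrolysis in dilute acid that the allyl ether tolerates.

Step 8
Reactants: 12 1-[4-(allyloxy)-3-methoxyphenyl]-2-hydroxyethanone
Product: 13 1-[4-(allyloxy)-3-methoxyphenyl]-2-{[2-(trimethylsilyl)ethoxy]methoxy}ethanone
Conditions: SEMCl, i-Pr2NEt, CH2Cl2, 0 °C → rt
Reagents that add atoms: 2-(trimethylsilyl)ethoxymethyl chloride, C[Si](C)(C)CCOCCl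
Why: O-alkylation of the primary hydroxyl group by the α-chloro ether (substitution through an oxocarbenium ion) with a hindered amine as acid scavenger, which does not enolise the ketone.

Step 9
Reactants: 8 6-(allyloxy)-2-fluoro-3-methoxy-4-(prenyloxy)benzoyl chloride; 13 1-[4-(allyloxy)-3-methoxyphenyl]-2-{[2-(trimethylsilyl)ethoxy]methoxy}ethanone
Product: 15 5-(allyloxy)-2-[4-(allyloxy)-3-methoxyphenyl]-8-methoxy-7-(prenyloxy)-3-{[2-(trimethylsilyl)ethoxy]methoxy}-4H-chromen-4-one, via 1,3-diketone 14 (not isolated)
Conditions: MgBr2·OEt2, i-Pr2NEt, CH2Cl2, 0 °C → rt; aqueous work-up; then K2CO3, DMF, 80 °C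
Reagents that add atoms: none
Why: Soft enolisation gives the chelated magnesium enolate of 13, which attacks the acyl chloride at carbon to form C3–C4; the magnesium 1,3-diketonate so formed resists a second acylation, and any enol ester from O-acylation is funnelled to the same diketonate by acyl transfer. With K2CO3 in warm DMF the enolate oxygen on the ring B side adds to C8a, the fluorine-bearing carbon ortho to the C4 carbonyl, giving a Meisenheimer anion stabilised by that carbonyl, and loss of fluoride forms O1–C8a. The closest known reaction type is the preparation of chromones, flavones and 4-quinolones from 2-fluorobenzoyl chlorides by acylation of an enolate or enamine followed by intramolecular nucleophilic aromatic substitution. Ring C closes as a six-membered ring by addition–elimination of oxygen at an aromatic sp2 carbon. No stereocentre is formed, since the labile diketone carbon becomes sp2 C3. The step needs C- over O-acylation, which the magnesium chelate secures, and a single substitution site, which is secured because fluoride is the only good leaving group on ring A and lies ortho to the acyl carbon, while the C5 and C7 oxygens are meta to C8a and the SEM ether on the central carbon is inert.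

Step 10
Reactants: 15 5-(allyloxy)-2-[4-(allyloxy)-3-methoxyphenyl]-8-methoxy-7-(prenyloxy)-3-{[2-(trimethylsilyl)ethoxy]methoxy}-4H-chromen-4-one
Product: 16 5-(allyloxy)-2-[4-(allyloxy)-3-methoxyphenyl]-3-hydroxy-8-methoxy-7-(prenyloxy)-4H-chromen-4-one
Conditions: Bu4NF, THF, 60 °C; then aq. NH4Cl
Reagents that add atoms: none
Why: Fluoride attacks silicon and the 2-silylethyl acetal fragments (fluoride-induced β-elimination) to expel the acidic C3 enol oxide, while allyl and prenyl ethers are inert to fluoride.

Step 11
Reactants: 16 5-(allyloxy)-2-[4-(allyloxy)-3-methoxyphenyl]-3-hydroxy-8-methoxy-7-(prenyloxy)-4H-chromen-4-one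
Product: 17 3,5-dihydroxy-2-(4-hydroxy-3-methoxyphenyl)-8-methoxy-7-(prenyloxy)-4H-chromen-4-one (CNP0210396.0)
Conditions: Pd(PPh3)4 (5 mol%), morpholine, THF, rt, under argon
Reagents that add atoms: none
Why: Tsuji–Trost deallylation, in which zerovalent palladium ionises the two unsubstituted allyl aryl ethers to π-allylpalladium complexes that morpholine intercepts, while the γ,γ-dimethylallyl (prenyl) ether, much slower in oxidative addition, is expected to remain.

**Compound list**

1 | 2,4-difluoro-3-methoxybenzoic acid | COc1c(F)ccc(C(=O)O)c1F | starting material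
2 | 2,4-difluoro-6-hydroxy-3-methoxybenzoic acid | COc1c(F)cc(O)c(C(=O)O)c1F | intermediate
3 | prenyl 2,4-difluoro-6-hydroxy-3-methoxybenzoate (not isolated) | COc1c(F)cc(O)c(C(=O)OCC=C(C)C)c1F | intermediate
4 | prenyl 6-(allyloxy)-2,4-difluoro-3-methoxybenzoate | COc1c(F)cc(OCC=C)c(C(=O)OCC=C(C)C)c1F | intermediate
5 | 3-methylbut-2-en-1-ol (prenyl alcohol) | CC(C)=CCO | starting material
6 | prenyl 6-(allyloxy)-2-fluoro-3-methoxy-4-(prenyloxy)benzoate | COc1c(OCC=C(C)C)cc(OCC=C)c(C(=O)OCC=C(C)C)c1F | intermediate
7 | 6-(allyloxy)-2-fluoro-3-methoxy-4-(prenyloxy)benzoic acid | COc1c(OCC=C(C)C)cc(OCC=C)c(C(=O)O)c1F | intermediate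
8 | 6-(allyloxy)-2-fluoro-3-methoxy-4-(prenyloxy)benzoyl chloride | COc1c(OCC=C(C)C)cc(OCC=C)c(C(Cl)=O)c1F | intermediate
9 | 1-(4-hydroxy-3-methoxyphenyl)ethanone (acetovanillone) | CC(=O)c1ccc(O)c(OC)c1 | starting material
10 | 1-[4-(allyloxy)-3-methoxyphenyl]ethanone | CC(=O)c1ccc(OCC=C)c(OC)c1 | intermediate
11 | 2-[4-(allyloxy)-3-methoxyphenyl]-2,2-dimethoxyethanol (not isolated) | COC(CO)(OC)c1ccc(OCC=C)c(OC)c1 | intermediate
12 | 1-[4-(allyloxy)-3-methoxyphenyl]-2-hydroxyethanone | O=C(CO)c1ccc(OCC=C)c(OC)c1 | intermediate
13 | 1-[4-(allyloxy)-3-methoxyphenyl]-2-{[2-(trimethylsilyl)ethoxy]methoxy}ethanone | C[Si](C)(C)CCOCOCC(=O)c1ccc(OCC=C)c(OC)c1 | intermediate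
14 | 1-[6-(allyloxy)-2-fluoro-3-methoxy-4-(prenyloxy)phenyl]-3-[4-(allyloxy)-3-methoxyphenyl]-2-{[2-(trimethylsilyl)ethoxy]methoxy}propane-1,3-dione (C2 racemic and enolisable; not isolated) | COc1c(OCC=C(C)C)cc(OCC=C)c(C(=O)C(OCOCC[Si](C)(C)C)C(=O)c2ccc(OCC=C)c(OC)c2)c1F | intermediate
15 | 5-(allyloxy)-2-[4-(allyloxy)-3-methoxyphenyl]-8-methoxy-7-(prenyloxy)-3-{[2-(trimethylsilyl)ethoxy]methoxy}-4H-chromen-4-one | COc1cc(-c2oc3c(OC)c(OCC=C(C)C)cc(OCC=C)c3c(=O)c2OCOCC[Si](C)(C)C)ccc1OCC=C | intermediate
16 | 5-(allyloxy)-2-[4-(allyloxy)-3-methoxyphenyl]-3-hydroxy-8-methoxy-7-(prenyloxy)-4H-chromen-4-one | COc1cc(-c2oc3c(OC)c(OCC=C(C)C)cc(OCC=C)c3c(=O)c2O)ccc1OCC=C | intermediate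
17 | 3,5-dihydroxy-2-(4-hydroxy-3-methoxyphenyl)-8-methoxy-7-[(3-methylbut-2-en-1-yl)oxy]-4H-chromen-4-one (no stereocentre) | COc1cc(-c2oc3c(OC)c(OCC=C(C)C)cc(O)c3c(=O)c2O)ccc1O | target

**Step count**

Total: 11 steps. Longest linear sequence: 8 steps (steps 1–5, 9, 10, 11).

**Steps most likely to fail**

Step 9. The acid chloride is flanked by two ortho substituents, so the enolate may be acylated on oxygen, or the chloride may be lost to hydrolysis, before the C3–C4 bond forms. The fallback sets out from acid 7 and ketone 13. Acid 7 is converted with 1H-benzotriazole and EDC·HCl in CH2Cl2 into the N-acylbenzotriazole F1, a neutral acyl donor. The lithium enolate of 13 (LiN(SiMe3)2, 2 equiv, THF, −78 °C) is then C-acylated by F1, a known regioselective route to 1,3-diketones from preformed enolates. This returns to diketone 14, which is closed to 15 with K2CO3 in DMF as in step 9.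

Step 3. Site selectivity may be poor: the alkoxide may attack the C2 fluoride beside the ester, or displace both fluorides. The fallback sets out from 4 and postpones the ether formation until ring C exists.
- Saponification (LiOH, THF/H2O) gives 6-(allyloxy)-2,4-difluoro-3-methoxybenzoic acid F2.
- The chloroenamine of step 5 gives the acid chloride F3.
- Acylation of 13 under the conditions of step 9 gives the 1,3-diketone F4.
- K2CO3 in DMF closes ring C onto the only fluoride that the enolate oxygen can reach, giving the 7-fluoroflavone F5.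
- The one remaining fluoride, now para to the C4 carbonyl, is displaced by potassium prenyloxide (5, KN(SiMe3)2, THF/DMF), as C7 fluorides of chromones and 4-quinolones are.

The fallback comes back to the route at 15.

Step 1. C–H activation of the electron-poor acid may be incomplete, or the di-ortho-substituted product may protodecarboxylate at 115 °C. The fallback sets out from 1. Fischer esterification (EtOH, H2SO4, reflux) gives ethyl 2,4-difluoro-3-methoxybenzoate F6, which cannot decarboxylate. Ester-directed ortho C–H oxygenation ([RuCl2(p-cymene)]2, K2S2O8, CF3CO2H/(CF3CO)2O, 80 °C) gives ethyl 2,4-difluoro-3-methoxy-6-(trifluoroacetoxy)benzoate F7. Aqueous NaOH then cleaves both esters, and acidification returns the route to 2.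

**Further compounds**

F1 | step 9 | [6-(allyloxy)-2-fluoro-3-methoxy-4-(prenyloxy)phenyl](1H-benzotriazol-1-yl)methanone | COc1c(OCC=C(C)C)cc(OCC=C)c(C(=O)n2nnc3ccccc32)c1F
F2 | step 3 | 6-(allyloxy)-2,4-difluoro-3-methoxybenzoic acid | COc1c(F)cc(OCC=C)c(C(=O)O)c1F
F3 | step 3 | 6-(allyloxy)-2,4-difluoro-3-methoxybenzoyl chloride | COc1c(F)cc(OCC=C)c(C(Cl)=O)c1F
F4 | step 3 | 1-[6-(allyloxy)-2,4-difluoro-3-methoxyphenyl]-3-[4-(allyloxy)-3-methoxyphenyl]-2-{[2-(trimethylsilyl)ethoxy]methoxy}propane-1,3-dione (C2 racemic and enolisable) | COc1c(F)cc(OCC=C)c(C(=O)C(OCOCC[Si](C)(C)C)C(=O)c2ccc(OCC=C)c(OC)c2)c1F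
F5 | step 3 | 5-(allyloxy)-2-[4-(allyloxy)-3-methoxyphenyl]-7-fluoro-8-methoxy-3-{[2-(trimethylsilyl)ethoxy]methoxy}-4H-chromen-4-one | COc1cc(-c2oc3c(OC)c(F)cc(OCC=C)c3c(=O)c2OCOCC[Si](C)(C)C)ccc1OCC=C
F6 | step 1 | ethyl 2,4-difluoro-3-methoxybenzoate | CCOC(=O)c1ccc(F)c(OC)c1F
F7 | step 1 | ethyl 2,4-difluoro-3-methoxy-6-(trifluoroacetoxy)benzoate | CCOC(=O)c1c(OC(=O)C(F)(F)F)cc(F)c(OC)c1F
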